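**Plan**

Labels: oxane ring O1, C2 (aryl), C3 (cinnamyl), C4, C5, C6; carbinol carbon C7. Retrosynthetic cuts, in order: the styrene C=C (cross metathesis); C6 back to a lactone carbonyl; C5–C7 (aldol condensation, then H and OH added across C5=C7); O1–C6, with O1 returned to C5, which shrinks the oxane to an oxolane-2-carbaldehyde; C2–aryl; C3–allyl.
Forward order: the five-membered ring O1–C2–C3–C4–C5 comes from (R)-5-(hydroxymethyl)butyrolactone, is allylated at C3 and arylated at C2, and then grows by C6 into the six-membered lactone. C7 with its aryl group, removal of the C6 oxygen, and the styrene follow.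
Enabling feature: C6 is a single carbon between O1 and C5. As a formyl group on C5 of the oxolane it can be made an acyl anion equivalent by a carbene catalyst, push O1 off C5, and take O1 back as an acyl carbon. The benzylic C2–O1 bond is never broken.
Reason for the smaller ring: in the five-membered 2-aryl oxocarbenium ion, hydride enters anti to the C3 allyl group and gives the contra-thermodynamic cis C2/C3 pair. The six-membered ion would take hydride axially and give the trans pair.
Stereochemistry: C5 of the starting lactone sets C3 (trans alkylation), and C3 sets C2 (hydride anti to allyl). The old C5 centre is then erased. C5 and C7 are set together by syn addition of H and B to the (E)-alkylidene lactone from the ring face opposite to the C2 and C3 groups. The E alkene comes from metathesis.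

Key step: step 6

Remark: TBS = tert-butyldimethylsilyl, TES = triethylsilyl. The hemiketal and the lactol are carried as anomer mixtures because the anomeric centre is removed in the next step. All starting materials are taken as catalogue compounds.

**Step 1**
Reactants: 1 (R)-5-(hydroxymethyl)dihydrofuran-2(3H)-one
Product: 2 (R)-5-[(triethylsilyloxy)methyl]dihydrofuran-2(3H)-one
Conditions: TESCl, imidazole, CH2Cl2, 0 °C → rt
Reagents that add atoms: chlorotriethylsilane, CC[Si](Cl)(CC)CC
Why: Silyl ether protection of a primary alcohol, giving a group bulky enough to steer the next alkylation and one that can later be oxidised directly to the aldehyde.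

**Step 2**
Reactants: 2 (R)-5-[(triethylsilyloxy)methyl]dihydrofuran-2(3H)-one; 3 allyl bromide
Product: 5 (3S,5R)-3-allyl-5-[(triethylsilyloxy)methyl]dihydrofuran-2(3H)-one, via lithium enolate 4 (not isolated)
Conditions: LDA, THF, −78 °C; 3, −78 → −40 °C
Reagents that add atoms: lithium diisopropylamide, CC(C)[N-]C(C)C.[Li+] (lithium in 4 only)
Why: Lactone enolate alkylation with 1,3-induction, in which allyl bromide should approach the planar enolate on the face opposite to the C5 silyloxymethyl group and so set C3 trans to it.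

**Step 3**
Reactants: 5 (3S,5R)-3-allyl-5-[(triethylsilyloxy)methyl]dihydrofuran-2(3H)-one; 6 (4-bromophenoxy)(tert-butyl)dimethylsilane
Product: 8 (3S,5R)-3-allyl-2-[4-(TBSO)phenyl]-5-[(triethylsilyloxy)methyl]tetrahydrofuran-2-ol (anomer mixture), via aryllithium 7 (not isolated)
Conditions: 6, n-BuLi, THF, −78 °C; then 5, −78 °C; aqueous work-up
Reagents that add atoms: n-butyllithium, [Li]CCCC (lithium in 7 only)
Why: Bromine–lithium exchange followed by 1,2-addition of the aryllithium to the lactone carbonyl, which should stop at the lithium hemiketal at −78 °C so that only one aryl group is taken up at C2.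

**Step 4**
Reactants: 8 (3S,5R)-3-allyl-2-[4-(TBSO)phenyl]-5-[(triethylsilyloxy)methyl]tetrahydrofuran-2-ol
Product: 9 (2R,3S,5R)-3-allyl-2-[4-(TBSO)phenyl]-5-[(triethylsilyloxy)methyl]tetrahydrofuran
Conditions: Et3SiH, BF3·OEt2, CH2Cl2, −78 °C
Reagents that add atoms: none
Why: Ionic hydrogenation of the hemiketal (Kursanov–Parnes type) through the planar 2-aryl oxocarbenium ion, in which the C3 allyl group should turn pseudoaxial to avoid the coplanar aryl ring, the C5 side chain stays pseudoequatorial, and Et3SiH should enter from the inside of this envelope anti to the allyl group, placing aryl and allyl cis at a temperature where neither C3 nor C2 is expected to equilibrate.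

**Step 5**
Reactants: 9 (2R,3S,5R)-3-allyl-2-[4-(TBSO)phenyl]-5-[(triethylsilyloxy)methyl]tetrahydrofuran
Product: 11 (2R,4S,5R)-4-allyl-5-[4-(TBSO)phenyl]tetrahydrofuran-2-carbaldehyde, via alkoxysulfonium chloride 10 (not isolated)
Conditions: (COCl)2, DMSO, CH2Cl2, −78 → −40 °C; Et3N, −78 °C → rt
Reagents that add atoms: dimethyl sulfoxide, CS(C)=O (SMe2 in 10 only); oxalyl chloride, O=C(Cl)C(=O)Cl (chloride in 10 only)
Why: Swern oxidation applied directly to a primary triethylsilyl ether, in which the chlorosulfonium salt exchanges the silyl group for the alkoxysulfonium unit and Et3N then releases the aldehyde, while the aryl silyl ether stays and any epimerisation at C5 is harmless because that centre is erased in step 6.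

**Step 6**
Reactants: 11 (2R,4S,5R)-4-allyl-5-[4-(TBSO)phenyl]tetrahydrofuran-2-carbaldehyde
Product: 12 (5R,6R)-5-allyl-6-[4-(TBSO)phenyl]tetrahydro-2H-pyran-2-one
Conditions: IMes·HCl (1,3-dimesitylimidazolium chloride, 10 mol %), DBU (10 mol %), CH2Cl2, rt
Reagents that add atoms: none
Why: The carbene freed from IMes·HCl adds to the formyl carbon C6 and a proton shift gives the Breslow enaminol, in which C6 is nucleophilic (polarity reversal); its electron pair pushes O1 off the neighbouring C5, the resulting enol is protonated at C5 to an acyl azolium ion, and the released C2 alkoxide attacks C6 and sets the carbene free again. The closest known reaction type is the carbene-catalysed ring expansion of oxacycloalkane-2-carbaldehydes to lactones, an internal redox esterification of an α-oxygenated aldehyde. The six-membered ring O1–C2–C3–C4–C5–C6 closes by a 6-exo-trig acyl substitution and is one atom (C6) larger than the oxolane it replaces. No stereocentre is created: C5 becomes CH2, and C2 and C3 keep their cis relation because the C2–O1 bond and all bonds at C3 stay intact. The step needs C5–O1 cleavage to outrun benzoin-type self-condensation and any attack on the allyl group; the leaving oxygen sits directly next to the nucleophilic carbon, the N-mesityl groups hinder dimerisation, and the unactivated terminal alkene is no acceptor for an acyl anion equivalent. The new C6 carbonyl also makes C5 the only acidic position for step 7.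

**Step 7**
Reactants: 12 (5R,6R)-5-allyl-6-[4-(TBSO)phenyl]tetrahydro-2H-pyran-2-one; 13 4-(tert-butyldimethylsilyloxy)benzaldehyde
Product: 17 (3E,5S,6R)-5-allyl-3-[4-(TBSO)benzylidene]-6-[4-(TBSO)phenyl]tetrahydro-2H-pyran-2-one, via lithium enolate 14 (not isolated), via lithium aldolate 15 (not isolated), via aldol mesylate 16 (not isolated)
Conditions: LiN(SiMe3)2, THF, −78 °C; 13; MsCl, −78 → 0 °C; DBU, 0 °C → rt
Reagents that add atoms: lithium bis(trimethylsilyl)amide, C[Si](C)(C)[N-][Si](C)(C)C.[Li+] (lithium in 14 and 15 only); methanesulfonyl chloride, CS(=O)(=O)Cl (mesyl group in 16 only)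
Why: Aldol condensation (aldol addition, mesylation, E1cB elimination) at the only enolisable position C5, which should give the thermodynamically preferred (E)-alkylidene lactone with the aryl group anti to the carbonyl whatever the configuration of the aldolate.

**Step 8**
Reactants: 17 (3E,5S,6R)-5-allyl-3-[4-(TBSO)benzylidene]-6-[4-(TBSO)phenyl]tetrahydro-2H-pyran-2-one
Product: 19 (3S,5S,6R)-5-allyl-3-{(R)-hydroxy[4-(TBSO)phenyl]methyl}-6-[4-(TBSO)phenyl]tetrahydro-2H-pyran-2-one, via benzylic boronate 18 (not isolated)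
Conditions: CuCl (5 mol %), DPEphos (5 mol %), NaOt-Bu (10 mol %), B2pin2, MeOH, THF, rt; then NaBO3·4H2O, THF/H2O, rt
Reagents that add atoms: bis(pinacolato)diboron, CC1(C)OB(B2OC(C)(C)C(C)(C)O2)OC1(C)C (Bpin in 18 only); sodium perborate, [Na+].[O-]OB=O (oxygen at C7)
Why: Copper-catalysed conjugate borylation–protonation followed by stereoretentive C–B oxidation, in which the copper boryl species should add to the ring face opposite to the C2 aryl and C3 allyl groups and the copper enolate should be protonated axially from that same face, so that net syn addition of H and B to the (E)-alkene fixes C5 cis to C3 and fixes C7, while the unactivated allyl group is left alone.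

**Step 9**
Reactants: 19 (3S,5S,6R)-5-allyl-3-{(R)-hydroxy[4-(TBSO)phenyl]methyl}-6-[4-(TBSO)phenyl]tetrahydro-2H-pyran-2-one
Product: 20 (3S,5S,6R)-5-allyl-3-{(R)-(TBSO)[4-(TBSO)phenyl]methyl}-6-[4-(TBSO)phenyl]tetrahydro-2H-pyran-2-one
Conditions: TBSCl, imidazole, DMF, rt
Reagents that add atoms: tert-butylchlorodimethylsilane, CC(C)(C)[Si](C)(C)Cl
Why: Silyl ether protection under mildly basic conditions, which avoids both retro-aldol cleavage and exposure of the benzylic lactone C2–O bond to a Lewis acidic silyl triflate.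

**Step 10**
Reactants: 20 (3S,5S,6R)-5-allyl-3-{(R)-(TBSO)[4-(TBSO)phenyl]methyl}-6-[4-(TBSO)phenyl]tetrahydro-2H-pyran-2-one
Product: 21 (3S,5S,6R)-5-allyl-3-{(R)-(TBSO)[4-(TBSO)phenyl]methyl}-6-[4-(TBSO)phenyl]tetrahydro-2H-pyran-2-ol (anomer mixture)
Conditions: i-Bu2AlH, CH2Cl2, −78 °C; aq. potassium sodium tartrate
Reagents that add atoms: none
Why: Partial reduction of a lactone, in which the aluminium hemiacetal is stable at −78 °C and gives the lactol only on work-up, so the ring stays closed and C5 is not epimerised.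

**Step 11**
Reactants: 21 (3S,5S,6R)-5-allyl-3-{(R)-(TBSO)[4-(TBSO)phenyl]methyl}-6-[4-(TBSO)phenyl]tetrahydro-2H-pyran-2-ol
Product: 22 (2R,3S,5R)-3-allyl-5-{(R)-(TBSO)[4-(TBSO)phenyl]methyl}-2-[4-(TBSO)phenyl]tetrahydro-2H-pyran
Conditions: Et3SiH (excess), BF3·OEt2, CH2Cl2, −78 °C
Reagents that add atoms: none
Why: Ionic reduction of a lactol through the unstabilised C6 oxocarbenium ion, whose capture by excess silane at −78 °C should outrun ionisation of the two benzylic C–O bonds and any attack by the terminal alkene, with no stereocentre formed at C6.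

**Step 12**
Reactants: 22 (2R,3S,5R)-3-allyl-5-{(R)-(TBSO)[4-(TBSO)phenyl]methyl}-2-[4-(TBSO)phenyl]tetrahydro-2H-pyran; 23 4-(tert-butyldimethylsilyloxy)styrene
Product: 24 tetrakis-TBS ether of the target, (2R,3S,5R)-3-{(E)-3-[4-(TBSO)phenyl]allyl}-5-{(R)-(TBSO)[4-(TBSO)phenyl]methyl}-2-[4-(TBSO)phenyl]tetrahydro-2H-pyran
Conditions: 23 (excess), second-generation Hoveyda–Grubbs catalyst (5 mol %), CH2Cl2, 40 °C
Reagents that add atoms: none
Why: Olefin cross metathesis of a terminal allyl group with a styrene, which should give the conjugated E alkene under thermodynamic control and is placed after step 11 so that the electron-rich styrene never meets a Lewis acid or an oxocarbenium ion.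

**Step 13**
Reactants: 24 tetrakis-TBS ether of the target
Product: 25 4-[(E)-3-{(2R,3S,5R)-5-[(R)-hydroxy(4-hydroxyphenyl)methyl]-2-(4-hydroxyphenyl)tetrahydro-2H-pyran-3-yl}prop-1-en-1-yl]phenol (target)
Conditions: TBAF, AcOH (1:1), THF, 0 °C → rt
Reagents that add atoms: none
Why: Fluoride-mediated global desilylation, buffered with acetic acid so that neither phenoxide-driven quinone methide formation nor acid-catalysed ionisation can scramble the benzylic centres C2 and C7.

**Compound list**

1 | (R)-5-(hydroxymethyl)dihydrofuran-2(3H)-one | O=C1CC[C@H](CO)O1 | starting material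
2 | (R)-5-[(triethylsilyloxy)methyl]dihydrofuran-2(3H)-one | O=C1CC[C@H](CO[Si](CC)(CC)CC)O1 | intermediate
3 | allyl bromide | C=CCBr | starting material
4 | lithium enolate of 2 | [Li+].[O-]C1=CC[C@H](CO[Si](CC)(CC)CC)O1 | intermediate
5 | (3S,5R)-3-allyl-5-[(triethylsilyloxy)methyl]dihydrofuran-2(3H)-one | C=CC[C@H]1C[C@H](CO[Si](CC)(CC)CC)OC1=O | intermediate
6 | (4-bromophenoxy)(tert-butyl)dimethylsilane | CC(C)(C)[Si](C)(C)Oc1ccc(Br)cc1 | starting material
7 | 4-(tert-butyldimethylsilyloxy)phenyllithium | [Li]c1ccc(O[Si](C)(C)C(C)(C)C)cc1 | intermediate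
8 | (3S,5R)-3-allyl-2-[4-(TBSO)phenyl]-5-[(triethylsilyloxy)methyl]tetrahydrofuran-2-ol, anomer mixture | C=CC[C@H]1C[C@H](CO[Si](CC)(CC)CC)OC1(O)c1ccc(O[Si](C)(C)C(C)(C)C)cc1 | intermediate
9 | (2R,3S,5R)-3-allyl-2-[4-(TBSO)phenyl]-5-[(triethylsilyloxy)methyl]tetrahydrofuran | C=CC[C@H]1C[C@H](CO[Si](CC)(CC)CC)O[C@H]1c1ccc(O[Si](C)(C)C(C)(C)C)cc1 | intermediate
10 | alkoxysulfonium chloride derived from 9 | C=CC[C@H]1C[C@H](CO[S+](C)C)O[C@H]1c1ccc(O[Si](C)(C)C(C)(C)C)cc1.[Cl-] | intermediate
11 | (2R,4S,5R)-4-allyl-5-[4-(TBSO)phenyl]tetrahydrofuran-2-carbaldehyde | C=CC[C@H]1C[C@H](C=O)O[C@H]1c1ccc(O[Si](C)(C)C(C)(C)C)cc1 | intermediate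
12 | (5R,6R)-5-allyl-6-[4-(TBSO)phenyl]tetrahydro-2H-pyran-2-one | C=CC[C@H]1CCC(=O)O[C@H]1c1ccc(O[Si](C)(C)C(C)(C)C)cc1 | intermediate
13 | 4-(tert-butyldimethylsilyloxy)benzaldehyde | CC(C)(C)[Si](C)(C)Oc1ccc(C=O)cc1 | starting material
14 | lithium enolate of 12 | [Li+].C=CC[C@H]1CC=C([O-])O[C@H]1c1ccc(O[Si](C)(C)C(C)(C)C)cc1 | intermediate
15 | lithium aldolate from 14 and 13, mixture at C5 and C7 | [Li+].C=CC[C@H]1CC(C([O-])c2ccc(O[Si](C)(C)C(C)(C)C)cc2)C(=O)O[C@H]1c1ccc(O[Si](C)(C)C(C)(C)C)cc1 | intermediate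
16 | aldol mesylate, mixture at C5 and C7 | C=CC[C@H]1CC(C(OS(C)(=O)=O)c2ccc(O[Si](C)(C)C(C)(C)C)cc2)C(=O)O[C@H]1c1ccc(O[Si](C)(C)C(C)(C)C)cc1 | intermediate
17 | (3E,5S,6R)-5-allyl-3-[4-(TBSO)benzylidene]-6-[4-(TBSO)phenyl]tetrahydro-2H-pyran-2-one | C=CC[C@H]1C/C(=C\c2ccc(O[Si](C)(C)C(C)(C)C)cc2)C(=O)O[C@H]1c1ccc(O[Si](C)(C)C(C)(C)C)cc1 | intermediate
18 | (3S,5S,6R)-5-allyl-3-{(R)-(pinacolatoboryl)[4-(TBSO)phenyl]methyl}-6-[4-(TBSO)phenyl]tetrahydro-2H-pyran-2-one | C=CC[C@H]1C[C@@H]([C@@H](B2OC(C)(C)C(C)(C)O2)c2ccc(O[Si](C)(C)C(C)(C)C)cc2)C(=O)O[C@H]1c1ccc(O[Si](C)(C)C(C)(C)C)cc1 | intermediate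
19 | (3S,5S,6R)-5-allyl-3-{(R)-hydroxy[4-(TBSO)phenyl]methyl}-6-[4-(TBSO)phenyl]tetrahydro-2H-pyran-2-one | C=CC[C@H]1C[C@@H]([C@@H](O)c2ccc(O[Si](C)(C)C(C)(C)C)cc2)C(=O)O[C@H]1c1ccc(O[Si](C)(C)C(C)(C)C)cc1 | intermediate
20 | (3S,5S,6R)-5-allyl-3-{(R)-(TBSO)[4-(TBSO)phenyl]methyl}-6-[4-(TBSO)phenyl]tetrahydro-2H-pyran-2-one | C=CC[C@H]1C[C@@H]([C@@H](O[Si](C)(C)C(C)(C)C)c2ccc(O[Si](C)(C)C(C)(C)C)cc2)C(=O)O[C@H]1c1ccc(O[Si](C)(C)C(C)(C)C)cc1 | intermediate
21 | (3S,5S,6R)-5-allyl-3-{(R)-(TBSO)[4-(TBSO)phenyl]methyl}-6-[4-(TBSO)phenyl]tetrahydro-2H-pyran-2-ol, anomer mixture | C=CC[C@H]1C[C@@H]([C@@H](O[Si](C)(C)C(C)(C)C)c2ccc(O[Si](C)(C)C(C)(C)C)cc2)C(O)O[C@H]1c1ccc(O[Si](C)(C)C(C)(C)C)cc1 | intermediate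
22 | (2R,3S,5R)-3-allyl-5-{(R)-(TBSO)[4-(TBSO)phenyl]methyl}-2-[4-(TBSO)phenyl]tetrahydro-2H-pyran | C=CC[C@H]1C[C@@H]([C@@H](O[Si](C)(C)C(C)(C)C)c2ccc(O[Si](C)(C)C(C)(C)C)cc2)CO[C@H]1c1ccc(O[Si](C)(C)C(C)(C)C)cc1 | intermediate
23 | 4-(tert-butyldimethylsilyloxy)styrene | C=Cc1ccc(O[Si](C)(C)C(C)(C)C)cc1 | starting material
24 | tetrakis-TBS ether of the target | CC(C)(C)[Si](C)(C)Oc1ccc(/C=C/C[C@H]2C[C@@H]([C@@H](O[Si](C)(C)C(C)(C)C)c3ccc(O[Si](C)(C)C(C)(C)C)cc3)CO[C@H]2c2ccc(O[Si](C)(C)C(C)(C)C)cc2)cc1 | intermediate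
25 | 4-[(E)-3-{(2R,3S,5R)-5-[(R)-hydroxy(4-hydroxyphenyl)methyl]-2-(4-hydroxyphenyl)tetrahydro-2H-pyran-3-yl}prop-1-en-1-yl]phenol | Oc1ccc(/C=C/C[C@H]2C[C@@H]([C@@H](O)c3ccc(O)cc3)CO[C@H]2c2ccc(O)cc2)cc1 | target

Total step count: 13. Longest linear sequence: 13 steps (1 → 25).

**Steps most likely to fail**

Step 8.
- Risk: face discrimination at the exocyclic carbon C7 may be weak. Boryl transfer to the electron-rich, trisubstituted acceptor may be slow. The catalytic alkoxide may epimerise C5 after protonation.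
- Fallback: it sets out from 17. Nucleophilic Weitz–Scheffer epoxidation (t-BuOOH, DBU, CH2Cl2) should deliver oxygen from the open ring face to C5 and C7 and give the spiro-epoxy lactone F1. SmI2 in THF/MeOH at −78 °C should then cleave the C5–O bond by two single-electron transfers and keep the C7–O bond. The samarium enolate should be protonated from the same open face. The fallback comes back to the route at 19.

Step 11.
- Risk: BF3·OEt2 may ionise the C2–O1 or the C7–O benzylic bond, which would lead to epimerisation, ring opening or over-reduction.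
- Fallback: it sets out from 21. A neutral redox condensation with PhSSPh and n-Bu3P in CH2Cl2 should give the phenylthio acetal F2. n-Bu3SnH with AIBN in toluene at 90 °C should then replace the sulfur by hydrogen through the C6 α-oxy radical, with no cation on the ring oxygen. The fallback comes back to the route at 22.

Step 4.
- Risk: hydride may be delivered to the wrong face of the oxocarbenium ion, or acid may equilibrate the product towards the trans C2/C3 pair.
- Fallback: it sets out from 8.
  - The open γ-hydroxy ketone tautomer of 8 is trapped with MsCl and Et3N as the keto mesylate F3.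
  - Reagent-controlled reduction with (+)-B-chlorodiisopinocampheylborane in THF at −25 °C should give the (R)-benzylic alcohol F4 without touching the alkene.
  - NaH in THF should close the oxolane by 5-exo-tet displacement of the mesylate, with inversion at C5 and retention at C2, to give the all-cis oxolane F5, the C5 epimer of 9.
  - Swern oxidation as in step 5 gives the epimeric aldehyde F6.
  - Because C5 is erased, the carbene-catalysed ring expansion of F6 comes back to the route at 12.

**Further compounds**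

F1 | step 8 | spiro-epoxy lactone (oxirane across C5–C7 of 17, oxygen on the face opposite to the allyl and C2 aryl groups) | C=CC[C@H]1C[C@]2(O[C@H]2c2ccc(O[Si](C)(C)C(C)(C)C)cc2)C(=O)O[C@H]1c1ccc(O[Si](C)(C)C(C)(C)C)cc1
F2 | step 11 | phenylthio acetal (6-phenylsulfanyl derivative of 22, anomer mixture) | C=CC[C@H]1C[C@@H]([C@@H](O[Si](C)(C)C(C)(C)C)c2ccc(O[Si](C)(C)C(C)(C)C)cc2)C(Sc2ccccc2)O[C@H]1c1ccc(O[Si](C)(C)C(C)(C)C)cc1
F3 | step 4 | (2R,4S)-4-[4-(TBSO)benzoyl]-1-(triethylsilyloxy)hept-6-en-2-yl methanesulfonate | C=CC[C@@H](C[C@H](CO[Si](CC)(CC)CC)OS(C)(=O)=O)C(=O)c1ccc(O[Si](C)(C)C(C)(C)C)cc1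
F4 | step 4 | (2R,4S)-4-{(R)-hydroxy[4-(TBSO)phenyl]methyl}-1-(triethylsilyloxy)hept-6-en-2-yl methanesulfonate | C=CC[C@@H](C[C@H](CO[Si](CC)(CC)CC)OS(C)(=O)=O)[C@@H](O)c1ccc(O[Si](C)(C)C(C)(C)C)cc1
F5 | step 4 | (2R,3S,5S)-3-allyl-2-[4-(TBSO)phenyl]-5-[(triethylsilyloxy)methyl]tetrahydrofuran | C=CC[C@H]1C[C@@H](CO[Si](CC)(CC)CC)O[C@H]1c1ccc(O[Si](C)(C)C(C)(C)C)cc1
F6 | step 4 | (2S,4S,5R)-4-allyl-5-[4-(TBSO)phenyl]tetrahydrofuran-2-carbaldehyde | C=CC[C@H]1C[C@@H](C=O)O[C@H]1c1ccc(O[Si](C)(C)C(C)(C)C)cc1
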